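**Retrosynthetic overview**
1. Rings A and B are salicylate rings: the ester-bearing carbon C1 lies between C2–OH and C6–CH3. In ring C, C1 lies between C2–OCH3 and C6–CH3. The C2–O bonds of rings A and B are therefore cut last, back to C2–H, by carbonyl-directed C–H oxygenation; each depside ester then has exactly one free ortho C–H and ring C has none.
2. The des-hydroxy tridepside is carried as the bis(4-nitrobenzyl) compound 11 (ether on the ring A 4-oxygen, ester on the ring C carboxyl). A free phenol next to a free 2,6-disubstituted acid would self-esterify in (CF3CO)2O, and plain benzyl groups would not last in hot CF3CO2H. One hydrogenation removes both groups after the key step.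
3. Compound 11 is cut at the B–C ester into acid 5 and phenol 10. Acid 5 is cut at the A–B ester into acid 3 and 4-hydroxy-2-methylbenzaldehyde 1, whose aldehyde stands in for the ring B carboxyl until a chlorite oxidation.
4. Phenol 10 comes from orsellinic acid 6: benzylation of CO2H and 4-OH, methylation of the hydrogen-bonded 2-OH, hydrogenolysis, then 4-nitrobenzylation of the carboxylate.
5. No ring is formed; the three benzene rings are bought. Bond order: A–B ester, B–C ester, the two aryl C–O bonds, then deprotection.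

Key step: step 9

Remark on the chemistry: 4-hydroxy-2-methylbenzaldehyde, orsellinic acid and 4-nitrobenzyl bromide are taken as purchasable; the target has no stereocenter.

**Route**

Step 1
Reactants: 1 4-hydroxy-2-methylbenzaldehyde
Product: 2 2-methyl-4-[(4-nitrophenyl)methoxy]benzaldehyde
Conditions: 4-nitrobenzyl bromide, K2CO3, DMF, rt
Reagents that add atoms: 4-nitrobenzyl bromide, O=[N+]([O-])c1ccc(CBr)cc1
Why: Williamson ether synthesis, in which the phenoxide of 1 displaces bromide from the reactive benzylic halide by SN2 while the aldehyde stays inert.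

Step 2
Reactants: 2 2-methyl-4-[(4-nitrophenyl)methoxy]benzaldehyde
Product: 3 2-methyl-4-[(4-nitrophenyl)methoxy]benzoic acid
Conditions: NaClO2, NaH2PO4, 2-methyl-2-butene, t-BuOH/THF/H2O, rt
Reagents that add atoms: sodium chlorite, [Na+].[O-]Cl=O
Why: Pinnick oxidation, in which chlorous acid adds to the aldehyde and fragments to the acid while 2-methyl-2-butene traps the HOCl formed, so the ether and the nitro group should be untouched.

Step 3
Reactants: 3 2-methyl-4-[(4-nitrophenyl)methoxy]benzoic acid; 1 4-hydroxy-2-methylbenzaldehyde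
Product: 4 4-formyl-3-methylphenyl 2-methyl-4-[(4-nitrophenyl)methoxy]benzoate
Conditions: EDC·HCl, DMAP (cat.), CH2Cl2, 0 °C to rt
Reagents that add atoms: none
Why: Steglich esterification, in which the O-acylisourea of the mono-ortho-substituted acid 3 is relayed by DMAP as an acylpyridinium ion to the only hydroxyl present, the phenol of 1.

Step 4
Reactants: 4 4-formyl-3-methylphenyl 2-methyl-4-[(4-nitrophenyl)methoxy]benzoate
Product: 5 2-methyl-4-({2-methyl-4-[(4-nitrophenyl)methoxy]benzoyl}oxy)benzoic acid
Conditions: NaClO2, NaH2PO4, 2-methyl-2-butene, t-BuOH/THF/H2O, rt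
Reagents that add atoms: sodium chlorite, [Na+].[O-]Cl=O
Why: Pinnick oxidation of the aryl aldehyde in a weakly acidic buffer, under which the aryl ester, the benzylic ether and the nitro group are stable.

Step 5
Reactants: 6 orsellinic acid (2,4-dihydroxy-6-methylbenzoic acid)
Product: 8 benzyl 4-(benzyloxy)-2-methoxy-6-methylbenzoate, via benzyl 4-(benzyloxy)-2-hydroxy-6-methylbenzoate 7 (not isolated)
Conditions: BnBr (2.05 equiv), K2CO3, DMF, rt; then MeI (excess), K2CO3, 50 °C
Reagents that add atoms: benzyl bromide, BrCc1ccccc1; iodomethane, CI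
Why: Sequential Williamson alkylations ranked by acidity and hydrogen bonding, in which the carboxylate and the free 4-OH take up the two equivalents of BnBr at room temperature and the 2-OH, held in a hydrogen bond to the ester carbonyl, reacts only afterwards with excess MeI on warming.

Step 6
Reactants: 8 benzyl 4-(benzyloxy)-2-methoxy-6-methylbenzoate
Product: 9 4-hydroxy-2-methoxy-6-methylbenzoic acid
Conditions: H2 (1 atm), 10% Pd/C, EtOAc/MeOH, rt
Reagents that add atoms: none
Why: Catalytic hydrogenolysis should cleave both benzylic C–O bonds (ester and aryl ether) and leave the methyl ether and the arene intact.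

Step 7
Reactants: 9 4-hydroxy-2-methoxy-6-methylbenzoic acid
Product: 10 (4-nitrophenyl)methyl 4-hydroxy-2-methoxy-6-methylbenzoate
Conditions: 4-nitrobenzyl bromide (1.05 equiv), KHCO3, DMF, rt
Reagents that add atoms: 4-nitrobenzyl bromide, O=[N+]([O-])c1ccc(CBr)cc1
Why: Chemoselective carboxylate alkylation, in which KHCO3 ionizes only the carboxylic acid and its anion attacks the unhindered benzylic CH2 by SN2, so the phenol should stay free.

Step 8
Reactants: 5 2-methyl-4-({2-methyl-4-[(4-nitrophenyl)methoxy]benzoyl}oxy)benzoic acid; 10 (4-nitrophenyl)methyl 4-hydroxy-2-methoxy-6-methylbenzoate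
Product: 11 (4-nitrophenyl)methyl 2-methoxy-6-methyl-4-{[2-methyl-4-({2-methyl-4-[(4-nitrophenyl)methoxy]benzoyl}oxy)benzoyl]oxy}benzoate
Conditions: EDC·HCl, DMAP (cat.), CH2Cl2, 0 °C to rt
Reagents that add atoms: none
Why: Steglich esterification of the aryl carboxylic acid of 5 with the unhindered 4-OH of 10, the only free nucleophile, while the 2,6-disubstituted 4-nitrobenzyl ester of 10 is too hindered to transacylate.

Step 9
Reactants: 11 (4-nitrophenyl)methyl 2-methoxy-6-methyl-4-{[2-methyl-4-({2-methyl-4-[(4-nitrophenyl)methoxy]benzoyl}oxy)benzoyl]oxy}benzoate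
Product: 13 (4-nitrophenyl)methyl 4-{[2-hydroxy-4-({2-hydroxy-6-methyl-4-[(4-nitrophenyl)methoxy]benzoyl}oxy)-6-methylbenzoyl]oxy}-2-methoxy-6-methylbenzoate, via bis(trifluoroacetate) 12 (not isolated)
Conditions: [RuCl2(p-cymene)]2 (5 mol %), PhI(OCOCF3)2 (3 equiv), CF3CO2H/(CF3CO)2O (3:1), 80 °C; then MeOH/H2O, rt
Reagents that add atoms: [bis(trifluoroacetoxy)iodo]benzene, O=C(OI(OC(=O)C(F)(F)F)c1ccccc1)C(F)(F)F; trifluoroacetic acid, OC(=O)C(F)(F)F (the trifluoroacetate oxygen is delivered by either, since they exchange)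
Why: In CF3CO2H the chloride-bridged dimer should become a divalent ruthenium trifluoroacetate that binds each depside carbonyl oxygen and, by carboxylate-assisted C–H ruthenation, forms a five-membered ruthenacycle at the only free ortho carbon of the ring A and ring B acyl units (C6–H of each 2-methylbenzoyl group, the carbon that becomes C2 of each salicylate); PhI(OCOCF3)2 oxidizes this to tetravalent ruthenium, and C–O reductive elimination releases the aryl trifluoroacetates of 12, which mild hydrolysis converts into the two hydrogen-bonded phenols of 13. The closest known reaction type is the ester-carbonyl-directed ortho C–H oxygenation of benzoate esters with this catalyst, oxidant and solvent system. No ring of the product is closed and no stereocenter is formed. The step needs acyl-side site selectivity at both esters and complete double conversion: the other ortho position of rings A and B is blocked by methyl, ring C has no ortho C–H, the aryloxy-side positions would need a less favourable six-membered chelate and on ring C are flanked by two substituents, and over-oxygenation is excluded because every ortho position is then occupied. The 4-nitrobenzyl ether and ester leave no free OH or CO2H, so (CF3CO)2O cannot cause intermolecular esterification, and both groups should resist hot CF3CO2H and the trivalent iodine oxidant.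

Step 10
Reactants: 13 (4-nitrophenyl)methyl 4-{[2-hydroxy-4-({2-hydroxy-6-methyl-4-[(4-nitrophenyl)methoxy]benzoyl}oxy)-6-methylbenzoyl]oxy}-2-methoxy-6-methylbenzoate
Product: 14 4-{[4-(2,4-dihydroxy-6-methylbenzoyloxy)-2-hydroxy-6-methylbenzoyl]oxy}-2-methoxy-6-methylbenzoic acid (target)
Conditions: H2 (1 atm), 10% Pd/C, THF/AcOH, rt; dilute HCl wash
Reagents that add atoms: none
Why: Catalytic hydrogenation reduces both nitro groups to anilines, and the resulting 4-aminobenzyl ether and ester are cleaved by hydrogenolysis (assisted by 1,6-elimination), the standard removal of 4-nitrobenzyl groups, which should leave the aryl esters intact while AcOH keeps the anilines protonated.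

**Compound list**
1 | 4-hydroxy-2-methylbenzaldehyde | Cc1cc(O)ccc1C=O | starting material
2 | 2-methyl-4-[(4-nitrophenyl)methoxy]benzaldehyde | Cc1cc(OCc2ccc(cc2)[N+](=O)[O-])ccc1C=O | intermediate
3 | 2-methyl-4-[(4-nitrophenyl)methoxy]benzoic acid | Cc1cc(OCc2ccc(cc2)[N+](=O)[O-])ccc1C(=O)O | intermediate
4 | 4-formyl-3-methylphenyl 2-methyl-4-[(4-nitrophenyl)methoxy]benzoate | Cc1cc(OCc2ccc(cc2)[N+](=O)[O-])ccc1C(=O)Oc1ccc(C=O)c(C)c1 | intermediate
5 | 2-methyl-4-({2-methyl-4-[(4-nitrophenyl)methoxy]benzoyl}oxy)benzoic acid | Cc1cc(OCc2ccc(cc2)[N+](=O)[O-])ccc1C(=O)Oc1ccc(C(=O)O)c(C)c1 | intermediate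
6 | orsellinic acid (2,4-dihydroxy-6-methylbenzoic acid) | Cc1cc(O)cc(O)c1C(=O)O | starting material
7 | benzyl 4-(benzyloxy)-2-hydroxy-6-methylbenzoate | Cc1cc(OCc2ccccc2)cc(O)c1C(=O)OCc1ccccc1 | intermediate (not isolated)
8 | benzyl 4-(benzyloxy)-2-methoxy-6-methylbenzoate | COc1cc(OCc2ccccc2)cc(C)c1C(=O)OCc1ccccc1 | intermediate
9 | 4-hydroxy-2-methoxy-6-methylbenzoic acid | COc1cc(O)cc(C)c1C(=O)O | intermediate
10 | (4-nitrophenyl)methyl 4-hydroxy-2-methoxy-6-methylbenzoate | COc1cc(O)cc(C)c1C(=O)OCc1ccc(cc1)[N+](=O)[O-] | intermediate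
11 | (4-nitrophenyl)methyl 2-methoxy-6-methyl-4-{[2-methyl-4-({2-methyl-4-[(4-nitrophenyl)methoxy]benzoyl}oxy)benzoyl]oxy}benzoate | COc1cc(OC(=O)c2ccc(OC(=O)c3ccc(OCc4ccc(cc4)[N+](=O)[O-])cc3C)cc2C)cc(C)c1C(=O)OCc1ccc(cc1)[N+](=O)[O-] | intermediate (key-step precursor)
12 | (4-nitrophenyl)methyl 2-methoxy-6-methyl-4-{[2-methyl-4-({2-methyl-4-[(4-nitrophenyl)methoxy]-6-(trifluoroacetoxy)benzoyl}oxy)-6-(trifluoroacetoxy)benzoyl]oxy}benzoate | COc1cc(OC(=O)c2c(C)cc(OC(=O)c3c(C)cc(OCc4ccc(cc4)[N+](=O)[O-])cc3OC(=O)C(F)(F)F)cc2OC(=O)C(F)(F)F)cc(C)c1C(=O)OCc1ccc(cc1)[N+](=O)[O-] | intermediate (not isolated)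
13 | (4-nitrophenyl)methyl 4-{[2-hydroxy-4-({2-hydroxy-6-methyl-4-[(4-nitrophenyl)methoxy]benzoyl}oxy)-6-methylbenzoyl]oxy}-2-methoxy-6-methylbenzoate | COc1cc(OC(=O)c2c(C)cc(OC(=O)c3c(C)cc(OCc4ccc(cc4)[N+](=O)[O-])cc3O)cc2O)cc(C)c1C(=O)OCc1ccc(cc1)[N+](=O)[O-] | intermediate (key-step product)
14 | 4-{[4-(2,4-dihydroxy-6-methylbenzoyloxy)-2-hydroxy-6-methylbenzoyl]oxy}-2-methoxy-6-methylbenzoic acid | COc1cc(OC(=O)c2c(C)cc(OC(=O)c3c(C)cc(O)cc3O)cc2O)cc(C)c1C(=O)O | target

**Step count**
Total: 10 steps. Longest linear sequence: 7 steps (1, 2, 3, 4, 8, 9, 10); the ring C branch (5, 6, 7) joins at step 8.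

**Steps most likely to fail**

Step 9. The aryl ester carbonyls are weaker donors than those of simple alkyl benzoates. Cyclometalation may therefore stall after one oxygenation, especially at ring B, or drift to the accessible aryloxy-side C–H of ring B. Acid-induced acyl exchange between the depside links at 80 °C is also possible. The fallback gives up late oxygenation and brings both hydroxyls in with the building blocks. It sets out from 10, uses purchased 2,4-dihydroxy-6-methylbenzaldehyde for rings A and B, and rejoins the route at 14. The aldehyde is dibenzylated (BnBr, K2CO3, DMF, 70 °C) to 2,4-bis(benzyloxy)-6-methylbenzaldehyde F1 and oxidized (NaClO2, NaH2PO4, 2-methyl-2-butene) to 2,4-bis(benzyloxy)-6-methylbenzoic acid F2. A second portion of the aldehyde is then acylated by F2 at its non-hydrogen-bonded 4-OH ((CF3CO)2O, toluene, rt) to give 4-formyl-3-hydroxy-5-methylphenyl 2,4-bis(benzyloxy)-6-methylbenzoate F3. Chlorite oxidation (NaClO2, sulfamic acid, aqueous dioxane) gives 4-{[2,4-bis(benzyloxy)-6-methylbenzoyl]oxy}-2-hydroxy-6-methylbenzoic acid F4. Carbodiimide esterification of F4 with 10 (DCC, toluene, rt; the hydrogen-bonded 2-OH does not compete) gives (4-nitrophenyl)methyl 4-[(4-{[2,4-bis(benzyloxy)-6-methylbenzoyl]oxy}-2-hydroxy-6-methylbenzoyl)oxy]-2-methoxy-6-methylbenzoate F5. Hydrogenation (H2, Pd/C, THF/AcOH) removes the two benzyl ethers and the 4-nitrobenzyl ester to give 14.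

Step 10. The aniline by-products may poison Pd/C so that the aryl ether cleavage stalls, or may attack the salicylate-type aryl esters by aminolysis during a long hydrogenation. The fallback sets out from 13 and returns at 14 without a noble metal or hydrogenolysis. Both nitro groups are reduced with Zn dust and NH4Cl in THF/H2O at rt to the bis(4-aminobenzyl) compound (4-aminophenyl)methyl 4-{[4-({4-[(4-aminophenyl)methoxy]-2-hydroxy-6-methylbenzoyl}oxy)-2-hydroxy-6-methylbenzoyl]oxy}-2-methoxy-6-methylbenzoate F6, which is not isolated. Warming in aqueous AcOH should then expel both aminobenzyl groups by 1,6-elimination to give 14.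

Step 5. Telescoping the two alkylations may lose the discrimination between the free 4-OH and the hydrogen-bonded 2-OH, because residual BnBr can alkylate the 2-phenoxide in the warm second stage; decarboxylation of unreacted acid is a further risk. The fallback differentiates the two phenols by acylation instead of alkylation. It sets out from 6 and 5 and returns at 11, so steps 6 to 8 are not needed. Orsellinic acid 6 is alkylated at the carboxylate only (4-nitrobenzyl bromide, KHCO3, DMF, rt) to (4-nitrophenyl)methyl 2,4-dihydroxy-6-methylbenzoate F7. Steglich coupling with 5 (EDC·HCl, DMAP, CH2Cl2) at the non-hydrogen-bonded 4-OH gives (4-nitrophenyl)methyl 2-hydroxy-6-methyl-4-{[2-methyl-4-({2-methyl-4-[(4-nitrophenyl)methoxy]benzoyl}oxy)benzoyl]oxy}benzoate F8. The one remaining phenol is then methylated (MeI, K2CO3, acetone, reflux) to give 11.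

**Further compounds**
F1 | step 9 | 2,4-bis(benzyloxy)-6-methylbenzaldehyde | Cc1cc(OCc2ccccc2)cc(OCc2ccccc2)c1C=O
F2 | step 9 | 2,4-bis(benzyloxy)-6-methylbenzoic acid | Cc1cc(OCc2ccccc2)cc(OCc2ccccc2)c1C(=O)O
F3 | step 9 | 4-formyl-3-hydroxy-5-methylphenyl 2,4-bis(benzyloxy)-6-methylbenzoate | Cc1cc(OCc2ccccc2)cc(OCc2ccccc2)c1C(=O)Oc1cc(C)c(C=O)c(O)c1
F4 | step 9 | 4-{[2,4-bis(benzyloxy)-6-methylbenzoyl]oxy}-2-hydroxy-6-methylbenzoic acid | Cc1cc(OCc2ccccc2)cc(OCc2ccccc2)c1C(=O)Oc1cc(C)c(C(=O)O)c(O)c1
F5 | step 9 | (4-nitrophenyl)methyl 4-[(4-{[2,4-bis(benzyloxy)-6-methylbenzoyl]oxy}-2-hydroxy-6-methylbenzoyl)oxy]-2-methoxy-6-methylbenzoate | COc1cc(OC(=O)c2c(C)cc(OC(=O)c3c(C)cc(OCc4ccccc4)cc3OCc3ccccc3)cc2O)cc(C)c1C(=O)OCc1ccc(cc1)[N+](=O)[O-]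
F6 | step 10 | (4-aminophenyl)methyl 4-{[4-({4-[(4-aminophenyl)methoxy]-2-hydroxy-6-methylbenzoyl}oxy)-2-hydroxy-6-methylbenzoyl]oxy}-2-methoxy-6-methylbenzoate | COc1cc(OC(=O)c2c(C)cc(OC(=O)c3c(C)cc(OCc4ccc(N)cc4)cc3O)cc2O)cc(C)c1C(=O)OCc1ccc(N)cc1
F7 | step 5 | (4-nitrophenyl)methyl 2,4-dihydroxy-6-methylbenzoate | Cc1cc(O)cc(O)c1C(=O)OCc1ccc(cc1)[N+](=O)[O-]
F8 | step 5 | (4-nitrophenyl)methyl 2-hydroxy-6-methyl-4-{[2-methyl-4-({2-methyl-4-[(4-nitrophenyl)methoxy]benzoyl}oxy)benzoyl]oxy}benzoate | Cc1cc(OC(=O)c2ccc(OC(=O)c3ccc(OCc4ccc(cc4)[N+](=O)[O-])cc3C)cc2C)cc(O)c1C(=O)OCc1ccc(cc1)[N+](=O)[O-]
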